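Incoming ligand is conserved: what was charged stands either free or bound, and each complex with two exchanged binds two of it. The quick number asked for rests on that count, for these flasks and runs:

| flask | starting complex | incoming ligand | leaving ligand | remark | time |
|---|---|---|---|---|---|
| south-east | 0.10 M | 0.11 M | 0.14 M | run made earlier |  |
| north-west | 0.10 M | 0.11 M | 0.37 M | run made earlier |  |
| Wednesday's | 0.10 M | 0.110 M | 0.120 M |  | 5.0 d |
| Monday's | 0.10 M | 0.110 M | 0.250 M |  | 5.0 d |
| Thursday's | 0.10 M | 0.110 M | 0.500 M |  | 5.0 d |

| run | time / d | complex with two exchanged / % |
|---|---|---|
| south-east | 0.625 | 5.8 |
| south-east | 1.25 | 14.1 |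
| south-east | 2.08 | 20.5 |
| south-east | 2.50 | 21.9 |
| north-west | 0.625 | 7.1 |
| north-west | 1.25 | 14.5 |
| north-west | 2.08 | 21.3 |
| north-west | 2.50 | 23.2 |

(readings scatter by 1 percentage point)

* amount of complex with two exchanged at the end, in percent of the starting complex charged for Wednesday's, Monday's, Thursday's, in this order
* the course of these numbers from the first flask to the last (falls, then rises / hardly changes / rises all the way / rises, then falls / falls all the way)

- "hardly changes" means that all values lie within two and a half points (for a concentration: within two and a half percent of the largest)

Two exchanges on each starting complex need 0.200 M of incoming ligand, and the charge is 0.110 M, so incoming ligand is the limiting reagent: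

ceiling = c(incoming ligand) / (2 · c(starting complex)) = 55.0%

This ceiling, the yield of complex with two exchanged that the charge of incoming ligand allows, contains no leaving ligand. The earlier runs do not part beyond their scatter either: they differ 2.64-fold in leaving ligand, yet at 2.50 d they read 21.9% and 23.2%, a gap of 1.3 percentage points with a scatter of 1 point per reading. So Wednesday's, Monday's and Thursday's get one number.

As a rough reckoning of my own, the shortfall below the ceiling is treated as a first-order lag. The mean of the two runs climbs from 14.3% at 1.25 d to 22.5% at 2.50 d, which gives a time constant, as a reading:

τ = (mean shortfall) / (mean slope) = 5.54 d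

end value = ceiling − (ceiling − 22.5%) · exp(−(5.0 d − 2.50 d) / τ) = 34.3%

The forecast gives 26%, 26%, 26%, a course that hardly changes: the averaged curve “extrapolates to a plateau near” that figure. My reckoning shares the shape but parts on the level, with 34.3% standing higher than 26%.

The flasks give 32.3%, 32.3%, 32.3%, a course that hardly changes.

    starting complex ⇌ dormant form (K = 0.380, k = 0.0400 h⁻¹)
    complex with one exchanged + incoming ligand → leaving ligand + complex with two exchanged (k = 0.430 M⁻¹ h⁻¹)
    starting complex + incoming ligand → leaving ligand + complex with one exchanged (k = 0.270 M⁻¹ h⁻¹)
    starting complex + complex with one exchanged → side product (k = 0.300 M⁻¹ h⁻¹)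

On Wednesday's, that end value is 58.7% of the ceiling, while side product, in a percentage where each counts as two, stands at 32.7% of the starting complex charged. Thursday's is charged with the same 0.110 M of incoming ligand and 0.10 M of starting complex, so the ceiling reckons the same. At 50.0 d its complex with two exchanged stands at 41.0%, which is 74.5% of the ceiling, with incoming ligand at 0.464% of its charge.

The readings come from a simulation for substances that don't exist; the scatter is artificial.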